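**Retrosynthetic overview**

1. Labels: lactone ring O–C2(=O)–C1–C10(CH3)–C9–C8(CH3); ring B C10–C5–C6–C7–C8–C9; acid arm C5–C4(CH3)2–C3O2H; side chain C9–C11(OH)–C12–C13(OH)(CH3)–C14=C15. The route rests on the 1,5-dicarbonyl chain C2(=O)–C1–C10–C5–C6(=O), which runs through the lactone ring and ring B and meets at the quaternary C10.
2. Key disconnection: reconnect C1–C6 (retro-aldol), then cut C5–C6 and C1–C10 (retro-[2+2]) to reach 4-silyloxy-5,6-dihydropyran-2-one 14 carrying the isopropenyl group on C9 (de Mayo reaction). This one step closes ring B and the bridged δ-lactone.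
3. 14 comes from 4-hydroxypyranone 13 and aldehyde 11 (Roskamp homologation, lactonisation). C8 and C9 are set by Sharpless epoxidation of Z-allylic alcohol 6 and anti opening at C9 with an isopropenyl cuprate.
4. After the key step: exo-face reduction at C6; diazoacetate C–H insertion at C5 (temporary γ-lactone C6–O–C3); gem-dimethylation at C4; then the C11 aldehyde is elaborated by allylation, ozonolysis, vinyl addition, oxidation and chelate-controlled methyl addition (C11, C13).
5. End: saponification of both lactones, silylation of the C6 and C11 hydroxyls, re-closure of the δ-lactone on O8, desilylation. Ring order: pyranone (sacrificed), ring B plus δ-lactone (key step), γ-lactone (temporary), δ-lactone (final).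

Key step: step 12

Remark: the drawn form of the target (free C3 acid, free C6 hydroxyl, lactone on the tertiary O8) is assumed to be isolable; the last steps are arranged so that the C2 acid can close only on O8 and the C6 hydroxyl is released last, under buffered conditions.

**Step 1**
Reactants: 1 but-3-yn-1-ol
Product: 2 tert-butyl(but-3-yn-1-yloxy)dimethylsilane
Conditions: TBSCl, imidazole, CH2Cl2, 0 °C to rt
Reagents that add atoms: tert-butyldimethylsilyl chloride, CC(C)(C)[Si](C)(C)Cl
Why: Standard silylation of a primary alcohol; the ether masks the future C6 oxygen through the organometallic steps.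

**Step 2**
Reactants: 2
Product: 4 ethyl 5-[(tert-butyldimethylsilyl)oxy]pent-2-ynoate, via lithium acetylide 3 (not isolated)
Conditions: n-BuLi, THF, −78 °C; ClCO2Et, −78 to 0 °C
Reagents that add atoms: ethyl chloroformate, CCOC(=O)Cl
Why: Acylation of a lithium acetylide with a chloroformate is the standard route to 2-alkynoates.

**Step 3**
Reactants: 4
Product: 5 ethyl (Z)-5-[(tert-butyldimethylsilyl)oxy]-3-methylpent-2-enoate
Conditions: Me2CuLi (from MeLi and CuI), THF, −78 °C; MeOH then aq. NH4Cl at −78 °C
Reagents that add atoms: lithium dimethylcuprate, [Li+].C[Cu-]C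
Why: syn-Carbocupration of the ynoate at low temperature places the methyl group trans to the ester, so C7 and the future C11 are cis (Z), the geometry that the epoxide route needs.

**Step 4**
Reactants: 5
Product: 6 (Z)-5-[(tert-butyldimethylsilyl)oxy]-3-methylpent-2-en-1-ol
Conditions: i-Bu2AlH (2.2 equiv), CH2Cl2, −78 °C; Rochelle salt
Reagents that add atoms: none
Why: 1,2-Reduction of the enoate with DIBAL-H gives the allylic alcohol without change of alkene geometry.

**Step 5**
Reactants: 6
Product: 7 [(2R,3S)-3-{2-[(tert-butyldimethylsilyl)oxy]ethyl}-3-methyloxiran-2-yl]methanol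
Conditions: Ti(OiPr)4 (10 mol%), D-(−)-diisopropyl tartrate (12 mol%), t-BuOOH, 4 Å MS, CH2Cl2, −20 °C
Reagents that add atoms: tert-butyl hydroperoxide, CC(C)(C)OO
Why: Sharpless asymmetric epoxidation; the D-tartrate delivers oxygen to the face that gives 2R (future C9), and the Z geometry then fixes 3S (C8).

**Step 6**
Reactants: 7
Product: 8 (2S,3S)-5-[(tert-butyldimethylsilyl)oxy]-3-methyl-2-(prop-1-en-2-yl)pentane-1,3-diol
Conditions: isopropenylMgBr (3.5 equiv), CuI (15 mol%), THF, −30 to 0 °C; aq. NH4Cl
Reagents that add atoms: isopropenylmagnesium bromide, CC(=C)[Mg]Br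
Why: Copper-catalysed SN2 opening of a 3,3-disubstituted 2,3-epoxy alcohol occurs at the secondary carbon with inversion (the tertiary carbon is blocked), which sets C9 (S) next to the retained tertiary carbinol C8 (S).

**Step 7**
Reactants: 8
Product: 9 (2S,3S)-1-(benzyloxy)-5-[(tert-butyldimethylsilyl)oxy]-3-methyl-2-(prop-1-en-2-yl)pentan-3-ol
Conditions: NaH (1.1 equiv), BnBr (1.05 equiv), Bu4NI (cat.), THF, 0 °C to rt
Reagents that add atoms: benzyl bromide, BrCc1ccccc1
Why: Williamson etherification; only the primary alkoxide is alkylated and the tertiary hydroxyl stays free.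

**Step 8**
Reactants: 9
Product: 10 (3S,4S)-5-(benzyloxy)-3-methyl-4-(prop-1-en-2-yl)pentane-1,3-diol
Conditions: Bu4NF, THF, 0 °C to rt
Reagents that add atoms: none
Why: Fluoride cleaves the primary silyl ether; the benzyl ether, alkene and tertiary alcohol are inert.

**Step 9**
Reactants: 10
Product: 11 (3S,4S)-5-(benzyloxy)-3-hydroxy-3-methyl-4-(prop-1-en-2-yl)pentanal
Conditions: TEMPO (10 mol%), PhI(OAc)2 (1.1 equiv), CH2Cl2, rt
Reagents that add atoms: none
Why: Oxoammonium (TEMPO) oxidation stops at the aldehyde and cannot touch the tertiary hydroxyl.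

**Step 10**
Reactants: 11
Product: 13 (6S)-6-[(2S)-1-(benzyloxy)-3-methylbut-3-en-2-yl]-4-hydroxy-6-methyl-5,6-dihydro-2H-pyran-2-one, via δ-hydroxy-β-keto ester 12 (not isolated)
Conditions: N2CHCO2Et (1.3 equiv), SnCl2 (10 mol%), CH2Cl2, rt; then NaOH (0.1 M aq.), THF, rt; HCl to pH 2
Reagents that add atoms: ethyl diazoacetate, CCOC(=O)C=[N+]=[N-]
Why: Roskamp homologation converts the aldehyde into the β-keto ester, and base-mediated lactonisation of a δ-hydroxy-β-keto ester followed by acidification is the standard route to 6,6-disubstituted 4-hydroxy-5,6-dihydropyran-2-ones.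

**Step 11**
Reactants: 13
Product: 14 (6S)-6-[(2S)-1-(benzyloxy)-3-methylbut-3-en-2-yl]-4-[(tert-butyldimethylsilyl)oxy]-6-methyl-5,6-dihydro-2H-pyran-2-one
Conditions: TBSOTf (1.1 equiv), Et3N (1.5 equiv), CH2Cl2, −78 °C
Reagents that add atoms: tert-butyldimethylsilyl trifluoromethanesulfonate, CC(C)(C)[Si](C)(C)OS(=O)(=O)C(F)(F)F
Why: O-Silylation of the vinylogous acid locks the enol tautomer, the only photoactive form, as the conjugated 4-silyloxy enoate.

**Step 12**
Reactants: 14
Product: 16 bicyclic keto-lactone 9-[(benzyloxy)methyl]-1,5-dimethyl-2-oxabicyclo[3.3.1]nonane-3,7-dione (CH2OBn on the bridge carbon C9 syn to the lactone bridge; 8S,9S,10S in the route labels), via silyloxycyclobutane photoadduct 15 (not isolated)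
Conditions: hν (254 nm, quartz), MeCN (0.005 M, degassed), rt; then Bu4NF, AcOH, THF, 0 °C
Reagents that add atoms: none
Why: Proposed new method: excitation of the 4-silyloxy enoate (O=C2–C1=C6–OSi) should give a triplet whose C6 bonds to the CH2 terminus C5 of the isopropenyl group (six-membered ring, 1,6-closure), leaving a tertiary radical at C10 and an α-acyl radical at C1 that combine to the cyclobutane of 15; fluoride then frees the cyclobutanolate, which opens by retro-aldol cleavage of C1–C6 (relief of four-ring strain, lactone-stabilised carbanion at C1) to give 16. The closest known reaction types are intramolecular de Mayo reactions of dioxinones and of silyl or acyl enol derivatives of 1,3-dicarbonyl compounds, and the crossed photocycloaddition of 6-allylcyclohex-2-enones, which gives the same tricyclo[3.3.1.0(2,7)]nonane cage as 15; new here are the vinylogous silyl carbonate chromophore and the attachment of the tether to the ring carbon two atoms away from C6. Ring B (C10–C5–C6–C7–C8–C9) is closed by the C5–C6 bond and the lactone ring O–C2–C1–C10–C9–C8 by the C1–C10 radical recombination, while the original pyranone ring is lost in the retro-aldol. The new stereocentre C10 is controlled by C8 and C9: the one-carbon bridge C9 can only span cis positions, so the alkene must add to the pyranone face that carries C9, and only one configuration at C10 can form. The step needs C6–C5 (crossed) bonding rather than C6–C10 (straight, five-ring first), which the methyl group on C10 should secure (tertiary against primary radical, and no bond between two fully substituted carbons); silylation keeps the chromophore in its photoactive tautomer and lets 15 be opened under buffered conditions that do not eliminate the β-acyloxy ketone.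

**Step 13**
Reactants: 16
Product: 17 C6 endo-alcohol (16 with C6=O reduced to C6–OH cis to the C1–C2–O bridge)
Conditions: NaBH4, CeCl3·7H2O, MeOH, −78 °C; AcOH quench
Reagents that add atoms: none
Why: Luche reduction; hydride should attack C6 from the open exo face because the endo face is covered by the lactone bridge, giving the axial endo-alcohol of the target, and the cerium salt keeps the medium non-basic so the β-acyloxy ketone does not eliminate.

**Step 14**
Reactants: 17
Product: 19 C6 diazoacetate of 17, via glyoxylate tosylhydrazone ester 18 (not isolated)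
Conditions: TsNHN=CHCOCl, PhNMe2, CH2Cl2, 0 °C; then Et3N, 0 °C to rt
Reagents that add atoms: 2-[2-(4-methylbenzenesulfonyl)hydrazinylidene]acetyl chloride, Cc1ccc(cc1)S(=O)(=O)NN=CC(=O)Cl
Why: Acylation with the acid chloride and base-induced loss of sulfinate from the tosylhydrazone (Bamford–Stevens type) is the standard one-flask route to diazoacetates of hindered alcohols; acylating O6 also removes the only hydroxyl that could take over the C2 acyl group from O8.

**Step 15**
Reactants: 19
Product: 20 bis-lactone (new γ-lactone C6–O–C3(=O)–C4H2–C5, cis-fused on ring B)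
Conditions: Rh2(NHCOCH3)4 (1 mol%), CH2Cl2, reflux, slow addition of 19
Reagents that add atoms: none
Why: Dirhodium-carbenoid intramolecular C–H insertion of a cyclohexyl diazoacetate gives the five-membered lactone; the carboxamidate catalyst favours the more electron-rich C5–H (C7–H is deactivated by the β-acyloxy group on C8), and the axial C6–O can reach only the cis hydrogen, which sets C5.

**Step 16**
Reactants: 20
Product: 24 gem-dimethyl bis-lactone (C4(CH3)2), via C4 lithium enolate 21 (not isolated), via monomethyl lactone 22 (not isolated), via methylated lithium enolate 23 (not isolated)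
Conditions: LDA (1.1 equiv), THF, −78 °C; MeI; then LDA (1.3 equiv), −78 °C; MeI, DMPU, −78 to −30 °C
Reagents that add atoms: iodomethane, CI
Why: Two successive lactone enolate alkylations; C4 of the γ-lactone should be deprotonated in preference to C1 of the δ-lactone, which is neopentylic and whose enolisable axial hydrogen is screened by the syn-axial C11 benzyloxymethyl group.

**Step 17**
Reactants: 24
Product: 25 primary alcohol (C11–OH)
Conditions: H2 (1 atm), Pd(OH)2/C, EtOAc, rt
Reagents that add atoms: none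
Why: Hydrogenolysis of the benzyl ether; nothing else in 24 is reducible, and 25 is carried on at once.

**Step 18**
Reactants: 25
Product: 26 C11 aldehyde
Conditions: Dess–Martin periodinane, NaHCO3, CH2Cl2, 0 °C to rt
Reagents that add atoms: none
Why: Buffered Dess–Martin oxidation gives the hindered aldehyde without base, so C9 is not epimerised.

**Step 19**
Reactants: 26
Product: 28 (11S)-homoallylic alcohol (C11(OH)–CH2–CH=CH2), via diisopinocampheylborinate 27 (not isolated)
Conditions: (−)-Ipc2B(allyl) (from (+)-α-pinene), Et2O, −78 °C; then pH 7 buffer, H2O2, MeOH, 0 °C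
Reagents that add atoms: (−)-B-allyldiisopinocampheylborane, C=CCB([C@@H]1C[C@@H]2C[C@H]([C@H]1C)C2(C)C)[C@@H]1C[C@@H]2C[C@H]([C@H]1C)C2(C)C
Why: Brown allylation; the reagent from (+)-α-pinene adds allyl to the Si face of the aldehyde through a closed six-membered transition state, which gives 11S because C9 outranks the allyl carbon.

**Step 20**
Reactants: 28
Product: 30 β-hydroxy aldehyde (C13 aldehyde), via ozonide 29 (not isolated)
Conditions: O3, CH2Cl2, −78 °C; then PPh3, −78 °C to rt
Reagents that add atoms: ozone, [O-][O+]=O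
Why: Ozonolysis of the only alkene with reductive work-up gives the aldehyde, which is used crude.

**Step 21**
Reactants: 30
Product: 31 allylic alcohol (C13 epimers)
Conditions: CH2=CHMgBr (3 equiv), THF, −78 °C; aq. NH4Cl
Reagents that add atoms: vinylmagnesium bromide, C=C[Mg]Br
Why: Grignard addition to the aldehyde at −78 °C is much faster than attack on the two shielded lactones; the C13 configuration is irrelevant because it is oxidised next.

**Step 22**
Reactants: 31
Product: 32 β-hydroxy vinyl ketone (C13=O)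
Conditions: MnO2 (activated), CH2Cl2, rt
Reagents that add atoms: none
Why: MnO2 oxidises the allylic secondary alcohol chemoselectively and leaves the saturated C11 carbinol.

**Step 23**
Reactants: 32
Product: 33 (11S,13R)-diol bis-lactone
Conditions: MeMgBr (3.5 equiv), CH2Cl2/Et2O, −78 °C; aq. NH4Cl
Reagents that add atoms: methylmagnesium bromide, C[Mg]Br
Why: Chelation-controlled Grignard 1,2-addition; the ketone is held in a six-membered magnesium chelate with the C11 alkoxide, and attack on the face remote from the C11 substituent should give the 13R carbinol (11,13-syn with vinyl in the chain).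

**Step 24**
Reactants: 33
Product: 35 seco-diacid bis(triethylsilyl) ether (C6–OTES, C11–OTES; C8–OH, C13–OH, C2O2H and C3O2H free), via dipotassium seco-dicarboxylate 34 (not isolated)
Conditions: KOH, MeOH/H2O, 60 °C; evaporate; then Et3SiCl, imidazole, DMAP (cat.), DMF, 0 to 40 °C; aq. NaHCO3, then pH 5 buffer
Reagents that add atoms: potassium hydroxide, [K+].[OH-]; chlorotriethylsilane, CC[Si](CC)(CC)Cl
Why: Saponification opens both lactones (so any acyl migration in the earlier alkoxide steps is without consequence), the silyl chloride with imidazole silylates only the secondary C6 and C11 hydroxyls, and the silyl esters hydrolyse on work-up.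

**Step 25**
Reactants: 35
Product: 36 δ-lactone (C2 on O8) with C6–OTES, C11–OTES and free C3 acid
Conditions: EDC·HCl (1.2 equiv), DMAP (0.2 equiv), CH2Cl2, 0 °C to rt
Reagents that add atoms: none
Why: Steglich-type lactonisation; the unhindered CH2CO2H arm on C10 is activated and captured by the only hydroxyl within reach, the 1,3-diaxial tertiary C8–OH, while the C3 acid next to the gem-dimethyl group stays free.

**Step 26**
Reactants: 36
Product: 37 target (5R,6R,8S,9S,10R,11S,13R in the route labels)
Conditions: HF·pyridine, pyridine, THF, 0 °C to rt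
Reagents that add atoms: none
Why: Buffered fluoride desilylation removes both triethylsilyl ethers without base, so the C6 and C11 hydroxyls are released last without acyl migration.

**Compound list**

1 | but-3-yn-1-ol | C#CCCO | starting material
2 | tert-butyl(but-3-yn-1-yloxy)dimethylsilane | C#CCCO[Si](C)(C)C(C)(C)C | intermediate
3 | lithium acetylide of 2 | [Li]C#CCCO[Si](C)(C)C(C)(C)C | intermediate (not isolated)
4 | ethyl 5-[(tert-butyldimethylsilyl)oxy]pent-2-ynoate | CCOC(=O)C#CCCO[Si](C)(C)C(C)(C)C | intermediate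
5 | ethyl (Z)-5-[(tert-butyldimethylsilyl)oxy]-3-methylpent-2-enoate | CCOC(=O)/C=C(/C)CCO[Si](C)(C)C(C)(C)C | intermediate
6 | (Z)-5-[(tert-butyldimethylsilyl)oxy]-3-methylpent-2-en-1-ol | OC/C=C(/C)CCO[Si](C)(C)C(C)(C)C | intermediate
7 | [(2R,3S)-3-{2-[(tert-butyldimethylsilyl)oxy]ethyl}-3-methyloxiran-2-yl]methanol | OC[C@H]1O[C@@]1(C)CCO[Si](C)(C)C(C)(C)C | intermediate
8 | (2S,3S)-5-[(tert-butyldimethylsilyl)oxy]-3-methyl-2-(prop-1-en-2-yl)pentane-1,3-diol | OC[C@H](C(C)=C)[C@@](C)(O)CCO[Si](C)(C)C(C)(C)C | intermediate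
9 | (2S,3S)-1-(benzyloxy)-5-[(tert-butyldimethylsilyl)oxy]-3-methyl-2-(prop-1-en-2-yl)pentan-3-ol | c1ccccc1COC[C@H](C(C)=C)[C@@](C)(O)CCO[Si](C)(C)C(C)(C)C | intermediate
10 | (3S,4S)-5-(benzyloxy)-3-methyl-4-(prop-1-en-2-yl)pentane-1,3-diol | c1ccccc1COC[C@H](C(C)=C)[C@@](C)(O)CCO | intermediate
11 | (3S,4S)-5-(benzyloxy)-3-hydroxy-3-methyl-4-(prop-1-en-2-yl)pentanal | c1ccccc1COC[C@H](C(C)=C)[C@@](C)(O)CC=O | intermediate
12 | ethyl (5S,6S)-7-(benzyloxy)-5-hydroxy-5-methyl-3-oxo-6-(prop-1-en-2-yl)heptanoate | c1ccccc1COC[C@H](C(C)=C)[C@@](C)(O)CC(=O)CC(=O)OCC | intermediate (not isolated)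
13 | (6S)-6-[(2S)-1-(benzyloxy)-3-methylbut-3-en-2-yl]-4-hydroxy-6-methyl-5,6-dihydro-2H-pyran-2-one | CC(=C)[C@@H](COCc1ccccc1)[C@]2(C)CC(O)=CC(=O)O2 | intermediate
14 | (6S)-6-[(2S)-1-(benzyloxy)-3-methylbut-3-en-2-yl]-4-[(tert-butyldimethylsilyl)oxy]-6-methyl-5,6-dihydro-2H-pyran-2-one | CC(=C)[C@@H](COCc1ccccc1)[C@]2(C)CC(O[Si](C)(C)C(C)(C)C)=CC(=O)O2 | intermediate (key-step precursor)
15 | silyloxycyclobutane photoadduct (C5–C6 and C1–C10 bonds formed, C6–OTBS, cage forced by C8 and C9) | O=C1O[C@@]2(C)C[C@]3(O[Si](C)(C)C(C)(C)C)C[C@]([C@H]13)(C)[C@H]2COCc1ccccc1 | intermediate (not isolated)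
16 | 9-[(benzyloxy)methyl]-1,5-dimethyl-2-oxabicyclo[3.3.1]nonane-3,7-dione, CH2OBn syn to the lactone bridge (8S,9S,10S in route labels) | c1ccccc1COC[C@@H]1[C@]2(C)CC(=O)O[C@@]1(C)CC(=O)C2 | intermediate (key-step product)
17 | C6 endo-alcohol of 16 (C6–OH cis to the lactone bridge) | c1ccccc1COC[C@@H]1[C@]2(C)CC(=O)O[C@@]1(C)C[C@@H](O)C2 | intermediate
18 | C6 glyoxylate tosylhydrazone ester of 17 | c1ccccc1COC[C@@H]1[C@]2(C)CC(=O)O[C@@]1(C)C[C@@H](OC(=O)C=NNS(=O)(=O)c3ccc(C)cc3)C2 | intermediate (not isolated)
19 | C6 diazoacetate of 17 | c1ccccc1COC[C@@H]1[C@]2(C)CC(=O)O[C@@]1(C)C[C@@H](OC(=O)C=[N+]=[N-])C2 | intermediate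
20 | bis-lactone with cis-fused γ-lactone C6–O–C3(=O)–C4H2–C5 | c1ccccc1COC[C@@H]1[C@]2(C)CC(=O)O[C@@]1(C)C[C@H]3OC(=O)C[C@@H]23 | intermediate
21 | C4 lithium enolate of 20 | c1ccccc1COC[C@@H]1[C@]2(C)CC(=O)O[C@@]1(C)C[C@H]3OC([O-])=C[C@@H]23.[Li+] | intermediate (not isolated)
22 | C4-monomethyl bis-lactone (C4 epimers) | c1ccccc1COC[C@@H]1[C@]2(C)CC(=O)O[C@@]1(C)C[C@H]3OC(=O)C(C)[C@@H]23 | intermediate (not isolated)
23 | C4 lithium enolate of 22 | c1ccccc1COC[C@@H]1[C@]2(C)CC(=O)O[C@@]1(C)C[C@H]3OC([O-])=C(C)[C@@H]23.[Li+] | intermediate (not isolated)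
24 | C4 gem-dimethyl bis-lactone, C11–OBn | c1ccccc1COC[C@@H]1[C@]2(C)CC(=O)O[C@@]1(C)C[C@H]3OC(=O)C(C)(C)[C@@H]23 | intermediate
25 | C11 primary alcohol of the bis-lactone | OC[C@@H]1[C@]2(C)CC(=O)O[C@@]1(C)C[C@H]3OC(=O)C(C)(C)[C@@H]23 | intermediate
26 | C11 aldehyde of the bis-lactone | O=C[C@@H]1[C@]2(C)CC(=O)O[C@@]1(C)C[C@H]3OC(=O)C(C)(C)[C@@H]23 | intermediate
27 | C11 diisopinocampheylborinate of 28 | C=CC[C@H](OB([C@@H]1C[C@@H]2C[C@H]([C@H]1C)C2(C)C)[C@@H]1C[C@@H]2C[C@H]([C@H]1C)C2(C)C)[C@@H]1[C@]2(C)CC(=O)O[C@@]1(C)C[C@H]3OC(=O)C(C)(C)[C@@H]23 | intermediate (not isolated)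
28 | (11S)-homoallylic alcohol of the bis-lactone | C=CC[C@H](O)[C@@H]1[C@]2(C)CC(=O)O[C@@]1(C)C[C@H]3OC(=O)C(C)(C)[C@@H]23 | intermediate
29 | ozonide (1,2,4-trioxolane) of 28 | C1(OCOO1)C[C@H](O)[C@@H]1[C@]2(C)CC(=O)O[C@@]1(C)C[C@H]3OC(=O)C(C)(C)[C@@H]23 | intermediate (not isolated)
30 | (11S)-β-hydroxy aldehyde (C13 aldehyde) | O=CC[C@H](O)[C@@H]1[C@]2(C)CC(=O)O[C@@]1(C)C[C@H]3OC(=O)C(C)(C)[C@@H]23 | intermediate
31 | (11S)-allylic alcohol, C13 epimers | C=CC(O)C[C@H](O)[C@@H]1[C@]2(C)CC(=O)O[C@@]1(C)C[C@H]3OC(=O)C(C)(C)[C@@H]23 | intermediate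
32 | (11S)-β-hydroxy vinyl ketone | C=CC(=O)C[C@H](O)[C@@H]1[C@]2(C)CC(=O)O[C@@]1(C)C[C@H]3OC(=O)C(C)(C)[C@@H]23 | intermediate
33 | (11S,13R)-diol bis-lactone | C=C[C@](C)(O)C[C@H](O)[C@@H]1[C@]2(C)CC(=O)O[C@@]1(C)C[C@H]3OC(=O)C(C)(C)[C@@H]23 | intermediate
34 | dipotassium seco-dicarboxylate (both lactones open) | C=C[C@](C)(O)C[C@H](O)[C@H]1[C@@](C)(O)C[C@@H](O)[C@@H](C(C)(C)C(=O)[O-])[C@@]1(C)CC(=O)[O-].[K+].[K+] | intermediate (not isolated)
35 | seco-diacid with C6–OTES and C11–OTES | C=C[C@](C)(O)C[C@H](O[Si](CC)(CC)CC)[C@H]1[C@@](C)(O)C[C@@H](O[Si](CC)(CC)CC)[C@@H](C(C)(C)C(=O)O)[C@@]1(C)CC(=O)O | intermediate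
36 | δ-lactone (C2 on O8) with C6–OTES, C11–OTES, free C3 acid | C=C[C@](C)(O)C[C@H](O[Si](CC)(CC)CC)[C@@H]1[C@]2(C)CC(=O)O[C@@]1(C)C[C@@H](O[Si](CC)(CC)CC)[C@H]2C(C)(C)C(=O)O | intermediate
37 | CNP0297019.1 | C=C[C@](C)(O)C[C@H](O)[C@@H]1[C@]2(C)CC(=O)O[C@@]1(C)C[C@@H](O)[C@H]2C(C)(C)C(=O)O | target

**Step count and risk**

Total step count: 26. Longest linear sequence: 26 (fully linear from 1).

Steps most likely to fail:

1. Step 12 (key step). The first bond may form between C6 and C10 (five-ring, straight mode) instead of C6 and C5, or the triplet may decay through allylic hydrogen abstraction, so that the bridged skeleton is not formed. Fallback with known chemistry, from aldehyde 11 back to 16: vinylmagnesium bromide gives the dienol F1; ring-closing metathesis with the second-generation Grubbs catalyst closes ring B as the cyclohexenol F2 (C5=C10); MnO2 gives the enone F3; N-bromosuccinimide and ethyl vinyl ether convert the tertiary C8 hydroxyl into the bromoacetal F4; Bu3SnH and AIBN effect an Ueno–Stork 6-exo radical conjugate addition of the C1 radical to C10, giving the bicyclic acetal ketone F5 with C10 set cis by the axial C8–O tether; Jones oxidation (CrO3, H2SO4, acetone) converts the acetal into the lactone and returns 16.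

2. Step 16. Deprotonation may also occur at C1 of the δ-lactone, or the enolates may exchange protons, leading to methylation at C1 or an incomplete second methylation. Fallback from alcohol 17 back to 24: heating with 2,2,6-trimethyl-4H-1,3-dioxin-4-one in xylene gives the acetoacetate F6; diazo transfer (4-acetamidobenzenesulfonyl azide, Et3N) gives the diazoacetoacetate F7; Rh2(OAc)4-catalysed C–H insertion gives the α-acetyl γ-lactone F8, whose C4–H is far more acidic than C1–H; LiN(SiMe3)2 then paraformaldehyde gives the α-methylene γ-lactone F9 by deacetylative methylenation; conjugate reduction with LiBH(s-Bu)3 forms the C4 enolate regiospecifically and MeI traps it to give 24.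

3. Step 24. Silylation of the two hindered secondary hydroxyls may be incomplete, or a tertiary hydroxyl may be partly silylated, which would misdirect the lactonisation in step 25. Fallback from 33 to 37 without protecting groups: saponify as before to the salt 34, then acidify slowly to pH 3–4 at 0 °C and let the seco-diacid close by itself. This relies on the C2 arm closing on the 1,3-diaxial O8 faster than the hindered C3 acid closes on O6, and gives 37 directly; isomeric lactones would have to be separated.

**Further compounds**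

F1 | step 12 | (5S,6S)-7-(benzyloxy)-5-methyl-6-(prop-1-en-2-yl)hept-1-ene-3,5-diol (C3 epimers) | c1ccccc1COC[C@H](C(C)=C)[C@@](C)(O)CC(O)C=C
F2 | step 12 | 4-[(benzyloxy)methyl]-3,5-dimethylcyclohex-2-ene-1,5-diol (C1 epimers; C8 and C9 as in 11) | CC1=CC(O)C[C@](C)(O)[C@@H]1COCc1ccccc1
F3 | step 12 | 4-[(benzyloxy)methyl]-5-hydroxy-3,5-dimethylcyclohex-2-en-1-one | CC1=CC(=O)C[C@](C)(O)[C@@H]1COCc1ccccc1
F4 | step 12 | 4-[(benzyloxy)methyl]-5-(2-bromo-1-ethoxyethoxy)-3,5-dimethylcyclohex-2-en-1-one (acetal epimers) | CC1=CC(=O)C[C@](C)(OC(CBr)OCC)[C@@H]1COCc1ccccc1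
F5 | step 12 | 9-[(benzyloxy)methyl]-3-ethoxy-1,5-dimethyl-2-oxabicyclo[3.3.1]nonan-7-one (acetal epimers) | c1ccccc1COC[C@@H]1[C@]2(C)CC(OCC)O[C@@]1(C)CC(=O)C2
F6 | step 16 | C6 acetoacetate of 17 | c1ccccc1COC[C@@H]1[C@]2(C)CC(=O)O[C@@]1(C)C[C@@H](OC(=O)CC(C)=O)C2
F7 | step 16 | C6 2-diazo-3-oxobutanoate of 17 | c1ccccc1COC[C@@H]1[C@]2(C)CC(=O)O[C@@]1(C)C[C@@H](OC(=O)C(=[N+]=[N-])C(C)=O)C2
F8 | step 16 | C4-acetyl bis-lactone (C4 epimers) | c1ccccc1COC[C@@H]1[C@]2(C)CC(=O)O[C@@]1(C)C[C@H]3OC(=O)C(C(C)=O)[C@@H]23
F9 | step 16 | C4-methylene bis-lactone | c1ccccc1COC[C@@H]1[C@]2(C)CC(=O)O[C@@]1(C)C[C@H]3OC(=O)C(=C)[C@@H]23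
F0 | step 24 | none | none
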